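The ratio of two drains on the coupling partner, the catalyst's pull towards target against the feed's pull towards second product, is followed here through the violet flask.

    crystals ⇌ target, rate k1*(cs1 - [target]) while solid is left; crystals form when [target] > cs1 (cs1 = 8.2 mM, k1 = 0.157 min⁻¹)
    solid substrate ⇌ starting material, rate k2*(cs2 - [starting material]) while solid is left; crystals form when [starting material] > cs2 (cs2 = 18 mM, k2 = 0.108 min⁻¹)
    starting material + free catalyst ⇌ catalyst intermediate A (K3 = 45.3 L mol⁻¹, k3 = 328 L mol⁻¹ min⁻¹)
    coupling partner + catalyst intermediate B → free catalyst + second product (k4 = 3520 L mol⁻¹ min⁻¹)
    coupling partner + catalyst intermediate A → free catalyst + target (k5 = 193 L mol⁻¹ min⁻¹)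
    second substrate ⇌ dormant form (K6 = 0.22, k6 = 0.00563 min⁻¹)
    second substrate + free catalyst ⇌ catalyst intermediate B (K7 = 131 L mol⁻¹, k7 = 1600 L mol⁻¹ min⁻¹)

| setting | grey | violet | ochre | amber | green |
|---|---|---|---|---|---|
| solid substrate | 0.050 M | 0.050 M | 0.050 M | 0.050 M | 0.050 M |
| second substrate | 0.0500 M (fed, over 1.0 h) | 0.0500 M (fed, over 4.0 h) | 0.0500 M | 0.0500 M | 0.0500 M |
| coupling partner | 0.0500 M | 0.0500 M | 0.0500 M (in portions, 5, over 4.0 h) | 0.0500 M | 0.0500 M (fed, over 4.0 h) |
| free catalyst | 0.10 mM | 0.10 mM | 0.10 mM | 0.10 mM | 0.10 mM |
| time | 10 h | 10 h | 10 h | 10 h | 10 h |
| remark | all else is in the flask from the start; the feed brings no volume worth counting | all else is in the flask from the start; the feed brings no volume worth counting | first portion at the start, last at 4.0 h | everything together at the start | all else is in the flask from the start; the feed brings no volume worth counting |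

- target is meant together with its crystals
- solid, in amounts per volume of the solution: crystals, solid substrate
- at the start none of the solid substrate is in solution
- run time (grey): 10 h

- which flask leads in amount of target, in percent of the solid substrate charged ("all alike" within 1.5 percentage points) (grey / violet / ochre / amber / green / all alike)
- how much target is there at the end, in percent of the solid substrate charged: grey
- how much target is there at the end, in percent of the solid substrate charged: violet
- how much target is there at the end, in percent of the solid substrate charged: ochre
- how much target is there at the end, in percent of the solid substrate charged: amber
- how much target is there at the end, in percent of the solid substrate charged: green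

- Second substrate enters violet at 0.208 mM min⁻¹. At its charge, coupling partner captures catalyst intermediate B at 176 min⁻¹, far faster than that intermediate falls apart at 12.2 min⁻¹. So, while coupling partner lasts, second product is reckoned to form at the feed rate, and with coupling partner at its charge catalyst intermediate B is reckoned to hold little catalyst.

- Starting material is taken at its solubility, 18 mM, which holds while solid is left. Free catalyst binds it at 5.90 min⁻¹, and catalyst intermediate A falls back at 7.24 min⁻¹.

- Coupling partner captures catalyst intermediate A at a rate proportional to [coupling partner]. In steady state, target forms at the capture rate times the catalyst charge times the binding rate, over the sum of the three rates. That gives 0.250 mM min⁻¹ at the start and 0.159 mM min⁻¹ with 0.0250 M of coupling partner left.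

- The drain ratio, the mean target rate over the feed rate, is 0.761, with the mean taken at the middle of the fall. The share of coupling partner ending as target is reckoned as this ratio over one plus the ratio, and coupling partner and solid substrate are charged alike, so that share reads directly as percent of the solid substrate charged.

- From above, within this reckoning, holding the starting rate throughout gives 54.6%. That is 27.3 mM of target, less than the 32.0 mM of solid beyond solubility, so solid is reckoned to stay in the flask. The curve saturates, so its mean lies below the middle value, which tightens the bound to 43.2%.

- From below, within the same reckoning, the curve lies above a straight line from the starting rate to zero, and integrating that line gives 34.3%. On that line the coupling partner lasts 2.63 h, less than the feed time, so the whole charge is shared out during the feed.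

- Ochre, amber and green hold their second substrate from the start, so they have no feed rate and this ratio gives them no number.

- The forecast, reasoning from “Feeding the second substrate slowly”, names violet and gives grey 12%, violet 33%, ochre 4.3%, amber 4.8% and green 4.6%, which puts its violet below the bracket.

- The simulation puts violet in the lead, with grey 15.1%, violet 38.8%, ochre 5.06%, amber 4.95% and green 4.22%. Violet falls inside the bracket.

- In violet, with the coupling partner, the limiting reagent, at 0%, target against second product stands at 0.635, between the drain ratio 0.761 and the 0.522 of the lower bound. Grey, fed over 1.0 h instead of 4.0 h, carries a drain ratio of 0.190, its bracket runs from 12.5% to 16.0%, and grey holds 15.1%.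

(Its constants are invented; what happens was integrated by code.)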